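**Retrosynthetic overview**
1. Target ⇒ scopoletin + a (2R,3R)-vinyl epoxide. One Pd(0)-catalysed SN2′ (1,4) epoxide opening forms the aryl ether C–O bond and the E-trisubstituted alkene and frees the (R)-carbinol, whose C–O bond is never broken. This replaces the usual Williamson alkylation with a preformed chiral allylic halide.
2. Vinyl epoxide ⇒ (5E)-2,6-dimethylocta-5,7-dien-2-ol by regio- and enantioselective Shi mono-epoxidation of the trisubstituted alkene, which sets the only stereocentre that survives.
3. Diene ⇒ E-enal (Wittig) ⇒ 2,6-dimethylhept-5-en-2-ol (SeO2 allylic oxidation fixes the E geometry) ⇒ 6-methylhept-5-en-2-one + MeMgBr.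
4. Rings: the coumarin is bought intact as scopoletin. The only ring made is the oxirane (step 4), opened again in step 5. No protecting groups.

Assumption: only carbon-skeleton compounds are numbered, simple reagents are named with SMILES in the steps, and the π-allyl complex 8 is drawn in its η1 (σ-allyl) form with formal charges.

**Step 1**
Reactants: 1 6-methylhept-5-en-2-one (sulcatone)
Product: 2 2,6-dimethylhept-5-en-2-ol
Conditions: MeMgBr (1.2 equiv), THF, 0 °C → rt; H2O quench (aq NH4Cl wash)
Reagents that add atoms: methylmagnesium bromide, C[Mg]Br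
Why: Grignard 1,2-addition to an unhindered methyl ketone gives the tertiary alcohol, the trisubstituted alkene is inert and no stereocentre is formed.

**Step 2**
Reactants: 2 2,6-dimethylhept-5-en-2-ol
Product: 4 (2E)-6-hydroxy-2,6-dimethylhept-2-enal, via allylic diol 3 (not isolated)
Conditions: SeO2 (1.2 equiv), 1,4-dioxane/H2O (30:1), 80 °C
Reagents that add atoms: selenium dioxide, O=[Se]=O
Why: Riley (SeO2) allylic oxidation, in which the ene reaction/[2,3]-sigmatropic shift sequence oxidises the E-methyl group at the more substituted alkene terminus and leaves the alkene E, the allylic alcohol 3 formed first being oxidised on by SeO2 to the conjugated aldehyde while the tertiary OH cannot be oxidised.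

**Step 3**
Reactants: 4 (2E)-6-hydroxy-2,6-dimethylhept-2-enal
Product: 5 (5E)-2,6-dimethylocta-5,7-dien-2-ol
Conditions: Ph3PCH3Br (2.5 equiv), KOtBu (2.4 equiv), THF, 0 °C; then 4, −78 → 0 °C
Reagents that add atoms: methyltriphenylphosphonium bromide, C[P+](c1ccccc1)(c1ccccc1)c1ccccc1.[Br-]
Why: Wittig methylenation of the aldehyde with excess non-stabilised ylide (which tolerates the free tertiary OH) installs the terminal vinyl group without touching the existing E-trisubstituted alkene, and no stereocentre is formed.

**Step 4**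
Reactants: 5 (5E)-2,6-dimethylocta-5,7-dien-2-ol
Product: 6 4-[(2R,3R)-3-ethenyl-3-methyloxiran-2-yl]-2-methylbutan-2-ol
Conditions: D-fructose-derived Shi ketone (0.3 equiv), Oxone (1.4 equiv), K2CO3 (5.8 equiv), Bu4NHSO4 (cat.), MeCN/DMM (1:2), aq Na2B4O7–Na2EDTA buffer (pH ≈ 10.5), −10 → 0 °C; filtration through Et3N-deactivated silica, used at once
Reagents that add atoms: Oxone (potassium peroxymonosulfate), [K+].[O-]S(=O)(=O)OO
Why: Shi asymmetric epoxidation, in which the electrophilic chiral dioxirane attacks only the electron-rich trisubstituted alkene of the diene (the terminal vinyl group and the vinyl epoxide formed are far less nucleophilic) through the spiro transition state that gives (R,R)-epoxides from trans- and trisubstituted alkenes, so the ring CH carbon (the future C-4′) is set as R under a basic buffer that leaves the hydroxy epoxide uncyclised.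

**Step 5**
Reactants: 6 4-[(2R,3R)-3-ethenyl-3-methyloxiran-2-yl]-2-methylbutan-2-ol; 7 scopoletin (7-hydroxy-6-methoxy-2H-chromen-2-one)
Product: 9 7-{[(2E,4R)-4,7-dihydroxy-3,7-dimethyloct-2-en-1-yl]oxy}-6-methoxy-2H-chromen-2-one, via allylpalladium alkoxide 8 (not isolated)
Conditions: Pd(PPh3)4 (5 mol %), 7 (1.2 equiv), THF, 0 °C → rt, slow addition of 6
Reagents that add atoms: none
Why: Tsuji–Trost-type 1,4-(SN2′) opening of a vinyl epoxide by a phenol, in which Pd(0) ionises the allylic C–O bond to the zwitterionic π-allyl complex 8, its alkoxide deprotonates 7 (the only acidic OH present) and the phenoxide attacks the unhindered CH2 terminus, so the C-4′–O bond is never broken (R retained) and the bulky carbinol substituent sits syn on the π-allyl, with any branched or Z ether re-ionising, to give the E-alkene.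

**Compound list**
1 | 6-methylhept-5-en-2-one (sulcatone) | CC(=O)CCC=C(C)C | starting material
2 | 2,6-dimethylhept-5-en-2-ol | CC(C)=CCCC(C)(C)O | intermediate
3 | (2E)-2,6-dimethylhept-2-ene-1,6-diol (allylic diol) | OC/C(C)=C/CCC(C)(C)O | intermediate
4 | (2E)-6-hydroxy-2,6-dimethylhept-2-enal | O=C/C(C)=C/CCC(C)(C)O | intermediate
5 | (5E)-2,6-dimethylocta-5,7-dien-2-ol | C=C/C(C)=C/CCC(C)(C)O | intermediate
6 | 4-[(2R,3R)-3-ethenyl-3-methyloxiran-2-yl]-2-methylbutan-2-ol | C=C[C@@]1(C)O[C@@H]1CCC(C)(C)O | intermediate
7 | scopoletin (7-hydroxy-6-methoxy-2H-chromen-2-one) | COc1cc2ccc(=O)oc2cc1O | starting material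
8 | zwitterionic (η3-allyl)Pd(PPh3)2 (4R)-alkoxide from 6 (allylpalladium alkoxide, drawn η1 at C-1′) | CC(C)(O)CC[C@@H]([O-])/C(C)=C/C[Pd-]([P+](c1ccccc1)(c1ccccc1)c1ccccc1)[P+](c1ccccc1)(c1ccccc1)c1ccccc1 | intermediate
9 | 7-{[(2E,4R)-4,7-dihydroxy-3,7-dimethyloct-2-en-1-yl]oxy}-6-methoxy-2H-chromen-2-one | COc1cc2ccc(=O)oc2cc1OC/C=C(\C)[C@H](O)CCC(C)(C)O | target

**Totals**
Total step count: 5. Longest linear sequence: 5 steps (1 → 9); scopoletin 7 enters in the last step.

**Steps most likely to fail**

Step 5 (Pd-catalysed 1,4-O-allylation). The risks are E/Z and linear/branched mixtures, competing Pd-catalysed cyclisation by the C-7′ hydroxyl, and carrying through any ee shortfall from step 4. The fallback sets out from 6 (coupled with 7 as before, without demanding selectivity) and comes back at 9. The crude linear ethers, 9 together with its geometric isomer 7-{[(2Z,4R)-4,7-dihydroxy-3,7-dimethyloct-2-en-1-yl]oxy}-6-methoxy-2H-chromen-2-one F1, are not separated. They are oxidised at the allylic carbinol with MnO2 (CH2Cl2, rt; the tertiary OH is inert), giving the E-enone mixed with 7-{[(2Z)-7-hydroxy-3,7-dimethyl-4-oxooct-2-en-1-yl]oxy}-6-methoxy-2H-chromen-2-one F2. A trace of I2 in CH2Cl2 under light equilibrates this to the thermodynamically preferred 7-{[(2E)-7-hydroxy-3,7-dimethyl-4-oxooct-2-en-1-yl]oxy}-6-methoxy-2H-chromen-2-one F3. Corey–Bakshi–Shibata reduction with (S)-Me-CBS (20 mol %) and catecholborane (toluene, −78 °C; alkenyl as the large group, the same sense as acetophenone → (R)-1-phenylethanol) then gives 9. Geometry is now fixed thermodynamically and the stereocentre is set by the reagent, not carried through the π-allyl step.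

Step 4 (Shi mono-epoxidation). The risks are which alkene of the diene reacts and the ee on this 2-substituted diene. The fallback sets out from 4 and comes back at 6. Luche reduction of 4 (NaBH4, CeCl3·7H2O, MeOH, 0 °C) gives the allylic diol 3, this time isolated. Sharpless asymmetric epoxidation (Ti(OiPr)4, D-(−)-diisopropyl tartrate, t-BuOOH, 4 Å MS, CH2Cl2, −20 °C; NaOH/brine work-up, no acid) gives [(2R,3R)-3-(3-hydroxy-3-methylbutyl)-2-methyloxiran-2-yl]methanol F4. The primary allylic OH directs the titanium, so there is only one possible site, and the D-tartrate gives the (2R,3R)-epoxide. Parikh–Doering oxidation (SO3·pyridine, DMSO, iPr2NEt, 0 °C) gives (2S,3R)-3-(3-hydroxy-3-methylbutyl)-2-methyloxirane-2-carbaldehyde F5; the descriptor change at C-2 is a CIP effect only. Wittig methylenation (Ph3P=CH2, THF, −78 → 0 °C) returns 6.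

Step 2 (SeO2 oxidation). The risks are modest yield, over-oxidation and selenium-containing by-products. The fallback sets out from 2 and comes back at 4. Ozonolysis of 2 (O3, CH2Cl2/MeOH, −78 °C; Me2S) cleaves the trisubstituted alkene, releases acetone and gives 5,5-dimethyloxolan-2-ol F6, the lactol of the hydroxy aldehyde. Wittig olefination of this lactol with the stabilised ylide 2-(triphenylphosphoranylidene)propanal (toluene, 90 °C) rebuilds the enal 4 with the high E-selectivity usual for stabilised ylides, replacing allylic C–H oxidation by C=C cleavage and olefination.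

**Further compounds**
F1 | step 5 | 7-{[(2Z,4R)-4,7-dihydroxy-3,7-dimethyloct-2-en-1-yl]oxy}-6-methoxy-2H-chromen-2-one | COc1cc2ccc(=O)oc2cc1OC/C=C(/C)[C@H](O)CCC(C)(C)O
F2 | step 5 | 7-{[(2Z)-7-hydroxy-3,7-dimethyl-4-oxooct-2-en-1-yl]oxy}-6-methoxy-2H-chromen-2-one | COc1cc2ccc(=O)oc2cc1OC/C=C(/C)C(=O)CCC(C)(C)O
F3 | step 5 | 7-{[(2E)-7-hydroxy-3,7-dimethyl-4-oxooct-2-en-1-yl]oxy}-6-methoxy-2H-chromen-2-one | COc1cc2ccc(=O)oc2cc1OC/C=C(\C)C(=O)CCC(C)(C)O
F4 | step 4 | [(2R,3R)-3-(3-hydroxy-3-methylbutyl)-2-methyloxiran-2-yl]methanol | OC[C@@]1(C)O[C@@H]1CCC(C)(C)O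
F5 | step 4 | (2S,3R)-3-(3-hydroxy-3-methylbutyl)-2-methyloxirane-2-carbaldehyde | O=C[C@@]1(C)O[C@@H]1CCC(C)(C)O
F6 | step 2 | 5,5-dimethyloxolan-2-ol | CC1(C)CCC(O)O1
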